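**Retrosynthetic overview**
1. The target comes from global desilylation of its bis-silyl ether; the C7–O(aroyl) bond is cut next, back to a bicyclic C7–H ketone and a protected aryl carboxylic acid, joined by manganese-mediated radical α'-acyloxylation anti to C6–OTBS (this sets C7).
2. C7–CH3 comes from enolate methylation; the pyran (ring B, formed last) comes from 6-endo hydroalkoxylation of a 2-(hydroxymethyl)-3-enynyl cyclohexenone.
3. The enynone comes from acetylide 1,2-addition and oxidative 1,3-carbonyl transposition on the Baylis–Hillman adduct of (R)-5-silyloxycyclohex-2-enone; the C6–O stereocentre comes from copper-catalysed asymmetric conjugate borylation/oxidation of cyclohexenone.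
4. The acid comes from dianion self-condensation of methyl acetoacetate (arene ring C built de novo), then 4-O/2-O differentiation; the enyne comes from crotonaldehyde via its dibromo-olefin.
5. Ring order: carbocycle A is present from the start, arene C is built in a separate branch, pyran B is closed in step 9; the two halves meet in step 15.

The ferrocenyl diphosphine enantiomer that gives the (R)-boronate in step 1 is chosen by trial.
Locants C1–C8a are those of the isochromene core of the target, which is the (6S,7R) isomer with 6-OH and 7-O-aroyl trans.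

**Step 1**
Reactants: 1 cyclohex-2-en-1-one
Product: 3 (R)-3-hydroxycyclohexan-1-one, via (R)-3-(4,4,5,5-tetramethyl-1,3,2-dioxaborolan-2-yl)cyclohexan-1-one 2 (not isolated)
Conditions: B2pin2 (1.1 equiv), CuCl (3 mol%), NaOtBu (3 mol%), 1-[2-(diphenylphosphino)ferrocenyl]ethyldicyclohexylphosphine (Josiphos, 4 mol%) of the handedness that delivers 2, MeOH (2 equiv), THF, rt; then NaBO3·4H2O, THF/H2O, rt
Reagents that add atoms: sodium perborate ([Na+].[Na+].O[B-]1(O)OO[B-](O)(O)OO1)
Why: Copper-catalysed asymmetric conjugate borylation, in which the ligand-controlled 1,4-addition of the boryl-copper species sets C3 as R, followed by stereoretentive perborate oxidation of the C–B bond under conditions mild enough to avoid β-elimination.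

**Step 2**
Reactants: 3 (R)-3-hydroxycyclohexan-1-one
Product: 4 (R)-3-[(tert-butyldimethylsilyl)oxy]cyclohexan-1-one
Conditions: TBSCl, imidazole, DMF, rt
Reagents that add atoms: tert-butyldimethylsilyl chloride (CC(C)(C)[Si](C)(C)Cl)
Why: Standard imidazole-promoted silylation of the secondary alcohol, which blocks retro-aldol and elimination and later serves as the stereodirecting group (no new stereocentre).

**Step 3**
Reactants: 4 (R)-3-[(tert-butyldimethylsilyl)oxy]cyclohexan-1-one
Product: 5 (R)-5-[(tert-butyldimethylsilyl)oxy]cyclohex-2-en-1-one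
Conditions: LDA (1.1 equiv), THF, −78 °C; then N-tert-butylbenzenesulfinimidoyl chloride (1.2 equiv), −78 °C
Reagents that add atoms: none
Why: Mukaiyama dehydrogenation, in which LDA removes the C6 proton kinetically (remote from the bulky β-silyloxy group) and the S-sulfinimidoylated enolate undergoes syn-elimination to the enone, leaving the carbinol centre untouched.

**Step 4**
Reactants: 5 (R)-5-[(tert-butyldimethylsilyl)oxy]cyclohex-2-en-1-one, 6 formaldehyde
Product: 7 (R)-5-[(tert-butyldimethylsilyl)oxy]-2-(hydroxymethyl)cyclohex-2-en-1-one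
Conditions: 37% aq. CH2O (2 equiv), DMAP (20 mol%), THF/H2O (1:1), rt
Reagents that add atoms: none
Why: Morita–Baylis–Hillman hydroxymethylation, in which DMAP adds reversibly to the β-unsubstituted enone and the resulting enolate is trapped by formaldehyde at C2 (no stereocentre formed).

**Step 5**
Reactants: 7 (R)-5-[(tert-butyldimethylsilyl)oxy]-2-(hydroxymethyl)cyclohex-2-en-1-one
Product: 8 (R)-5-[(tert-butyldimethylsilyl)oxy]-2-{[(tert-butyldimethylsilyl)oxy]methyl}cyclohex-2-en-1-one
Conditions: TBSCl, imidazole, CH2Cl2, 0 °C to rt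
Reagents that add atoms: tert-butyldimethylsilyl chloride (CC(C)(C)[Si](C)(C)Cl)
Why: Silylation of the primary allylic alcohol so that the organolithium addition and the chromium oxidation that follow act only at the ketone and the tertiary carbinol.

**Step 6**
Reactants: 9 (E)-but-2-enal
Product: 10 (3E)-1,1-dibromopenta-1,3-diene
Conditions: CBr4 (2 equiv), PPh3 (2 equiv), Zn dust (2 equiv), CH2Cl2, rt, 24 h; then 9, rt
Reagents that add atoms: carbon tetrabromide (BrC(Br)(Br)Br)
Why: Corey–Fuchs (Ramirez) dibromo-olefination of the aldehyde by the ylide made from CBr4, PPh3 and Zn, which does not touch the (E)-alkene.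

**Step 7**
Reactants: 10 (3E)-1,1-dibromopenta-1,3-diene, 8 bis-silyl enone
Product: 12 (5R)-5-[(tert-butyldimethylsilyl)oxy]-2-{[(tert-butyldimethylsilyl)oxy]methyl}-1-[(3E)-pent-3-en-1-yn-1-yl]cyclohex-2-en-1-ol (C1 epimers), via lithium (E)-pent-3-en-1-yn-1-ide 11 (not isolated)
Conditions: 10 (1.5 equiv), n-BuLi (3.0 equiv), THF, −78 to 0 °C; then 8, −78 °C; aq. NH4Cl
Reagents that add atoms: none
Why: Second stage of the Corey–Fuchs sequence (Br/Li exchange, Fritsch–Buttenberg–Wiechell shift, deprotonation) gives the lithium acetylide, which adds 1,2 to the enone; the new carbinol centre forms as a mixture that is erased in step 8.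

**Step 8**
Reactants: 12 tertiary enynyl carbinol
Product: 13 (5S)-5-[(tert-butyldimethylsilyl)oxy]-2-{[(tert-butyldimethylsilyl)oxy]methyl}-3-[(3E)-pent-3-en-1-yn-1-yl]cyclohex-2-en-1-one
Conditions: pyridinium chlorochromate (3 equiv), 4 Å MS, CH2Cl2, rt
Reagents that add atoms: pyridinium chlorochromate ([O-][Cr](=O)(=O)Cl.c1cc[nH+]cc1)
Why: Dauben–Babler oxidative 1,3-transposition, in which the tertiary allylic chromate ester undergoes a [3,3] shift and is oxidised at the former alkene CH, placing the alkynyl group at the β-carbon and the silyloxy carbon β' to the new carbonyl (the carbinol centre is untouched; R becomes S only through CIP priorities).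

**Step 9**
Reactants: 13 bis-silyl ynenone
Product: 15 (6S)-6-[(tert-butyldimethylsilyl)oxy]-3-[(1E)-prop-1-en-1-yl]-6,7-dihydro-1H-isochromen-8(5H)-one, via (5S)-5-[(tert-butyldimethylsilyl)oxy]-2-(hydroxymethyl)-3-[(3E)-pent-3-en-1-yn-1-yl]cyclohex-2-en-1-one 14 (not isolated)
Conditions: NaAuCl4·2H2O (5 mol%), MeOH/CH2Cl2 (1:4), rt
Reagents that add atoms: none
Why: The gold salt in MeOH methanolyses the unhindered primary TBS ether, and the freed alcohol then adds to the gold-activated alkyne in a 6-endo-dig hydroalkoxylation (cycloisomerisation) at the distal, Michael-type carbon of the ynenone, which is favoured over 5-exo closure; the hindered secondary TBS ether and C6 are retained.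

**Step 10**
Reactants: 15 bicyclic vinylogous-ester ketone
Product: 16 (6S,7R)-6-[(tert-butyldimethylsilyl)oxy]-7-methyl-3-[(1E)-prop-1-en-1-yl]-6,7-dihydro-1H-isochromen-8(5H)-one (major; the 7S epimer is carried along)
Conditions: LDA (1.1 equiv), THF, −78 °C; MeI (3 equiv), −78 to −40 °C
Reagents that add atoms: iodomethane (CI)
Why: Kinetic enolate alkylation at the only sp3 α-carbon (C7), with MeI entering mainly anti to the adjacent OTBS group; the C7 configuration does not matter because C7 is planarised in step 15.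

**Step 11**
Reactants: 17 methyl 3-oxobutanoate (2 equiv)
Product: 18 methyl 2,4-dihydroxy-6-methylbenzoate
Conditions: NaH (1 equiv), THF, 0 °C; n-BuLi (1 equiv), −78 °C to rt; reflux, 24 h; aq. HCl
Reagents that add atoms: none
Why: Dianion self-condensation, in which the γ-carbanion of one acetoacetate dianion is acylated by the ester of a second (Claisen) and the resulting 3,5,7-triketo ester closes by intramolecular aldol condensation and aromatises to the resorcylate.

**Step 12**
Reactants: 18 methyl 2,4-dihydroxy-6-methylbenzoate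
Product: 20 methyl 2-methoxy-6-methyl-4-(tosyloxy)benzoate, via methyl 2-hydroxy-6-methyl-4-(tosyloxy)benzoate 19 (not isolated)
Conditions: TsCl (1.05 equiv), K2CO3 (4 equiv), acetone, rt, 6 h; then MeI (4 equiv), reflux, 16 h
Reagents that add atoms: p-toluenesulfonyl chloride (Cc1ccc(cc1)S(Cl)(=O)=O); iodomethane (CI)
Why: The free, more acidic 4-OH is sulfonylated selectively while the 2-OH is hydrogen-bonded to the ester, and the 2-OH is then methylated in the same pot under forcing Williamson conditions.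

**Step 13**
Reactants: 20 methyl 2-methoxy-6-methyl-4-(tosyloxy)benzoate
Product: 21 4-hydroxy-2-methoxy-6-methylbenzoic acid
Conditions: KOH (10 equiv), DMSO/H2O (4:1), 90 °C; then aq. HCl, 0 °C
Reagents that add atoms: potassium hydroxide ([K+].[OH-])
Why: Hot hydroxide saponifies the hindered ester and cleaves the aryl sulfonate at sulfur, unveiling the 4-OH with the 2-OMe in place; cold acidification avoids decarboxylation.

**Step 14**
Reactants: 21 4-hydroxy-2-methoxy-6-methylbenzoic acid
Product: 23 2-methoxy-6-methyl-4-[(triisopropylsilyl)oxy]benzoic acid, via triisopropylsilyl 2-methoxy-6-methyl-4-[(triisopropylsilyl)oxy]benzoate 22 (not isolated)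
Conditions: TIPSCl (2.4 equiv), imidazole (5 equiv), DMF, rt; then AcOH/THF/H2O (3:1:1), rt
Reagents that add atoms: chlorotriisopropylsilane (CC(C)[Si](Cl)(C(C)C)C(C)C)
Why: Exhaustive silylation followed by selective hydrolysis of the labile silyl ester leaves the robust aryl TIPS ether, which protects the phenol from oxidation in step 15.

**Step 15**
Reactants: 16 C7-methyl bicyclic ketone, 23 2-methoxy-6-methyl-4-[(triisopropylsilyl)oxy]benzoic acid
Product: 25 (6S,7R)-6-[(tert-butyldimethylsilyl)oxy]-7-methyl-8-oxo-3-[(1E)-prop-1-en-1-yl]-5,6,7,8-tetrahydro-1H-isochromen-7-yl 2-methoxy-6-methyl-4-[(triisopropylsilyl)oxy]benzoate, via manganese tris{2-methoxy-6-methyl-4-[(triisopropylsilyl)oxy]benzoate} 24 (not isolated)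
Conditions: Mn(OAc)3·2H2O (3 equiv), 23 (9.5 equiv), benzene, reflux, Dean–Stark, 2 h; then 16 (1 equiv), reflux, 12 h (surplus 23 recovered)
Reagents that add atoms: none
Why: Manganese triacetate α'-acyloxylation of an enone run with pre-exchanged aroate ligands, in which the trivalent manganese enolate of the vinylogous-ester ketone gives the tertiary C7 α-keto radical and a second trivalent manganese centre transfers the carboxylate to it on the face anti to the pseudo-axial C6–OTBS group, so the new C7–O bond is trans to C6–O (7R) from either C7 epimer of 16.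

**Step 16**
Reactants: 25 bis-silyl ether of the target
Product: 26 (6S,7R)-6-hydroxy-7-methyl-8-oxo-3-[(1E)-prop-1-en-1-yl]-5,6,7,8-tetrahydro-1H-isochromen-7-yl 4-hydroxy-2-methoxy-6-methylbenzoate
Conditions: TBAF (5 equiv), AcOH (5 equiv), THF, 0 °C to rt
Reagents that add atoms: none
Why: Buffered fluoride desilylation removes the aryl TIPS and secondary TBS ethers without base-induced retro-aldol or acyl migration (the di-ortho-substituted benzoate resists attack at its carbonyl), leaving both stereocentres untouched.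

**Compound list**
1 | cyclohex-2-en-1-one | O=C1C=CCCC1 | starting material
2 | (R)-3-(4,4,5,5-tetramethyl-1,3,2-dioxaborolan-2-yl)cyclohexan-1-one | O=C1C[C@H](B2OC(C)(C)C(C)(C)O2)CCC1 | intermediate (not isolated)
3 | (R)-3-hydroxycyclohexan-1-one | O=C1C[C@H](O)CCC1 | intermediate
4 | (R)-3-[(tert-butyldimethylsilyl)oxy]cyclohexan-1-one | O=C1C[C@H](O[Si](C)(C)C(C)(C)C)CCC1 | intermediate
5 | (R)-5-[(tert-butyldimethylsilyl)oxy]cyclohex-2-en-1-one | O=C1C[C@H](O[Si](C)(C)C(C)(C)C)CC=C1 | intermediate
6 | formaldehyde | C=O | starting material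
7 | (R)-5-[(tert-butyldimethylsilyl)oxy]-2-(hydroxymethyl)cyclohex-2-en-1-one | O=C1C[C@H](O[Si](C)(C)C(C)(C)C)CC=C1CO | intermediate
8 | (R)-5-[(tert-butyldimethylsilyl)oxy]-2-{[(tert-butyldimethylsilyl)oxy]methyl}cyclohex-2-en-1-one | O=C1C[C@H](O[Si](C)(C)C(C)(C)C)CC=C1CO[Si](C)(C)C(C)(C)C | intermediate
9 | (E)-but-2-enal | C/C=C/C=O | starting material
10 | (3E)-1,1-dibromopenta-1,3-diene | C/C=C/C=C(Br)Br | intermediate
11 | lithium (E)-pent-3-en-1-yn-1-ide | C/C=C/C#C[Li] | intermediate (not isolated)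
12 | (5R)-5-[(tert-butyldimethylsilyl)oxy]-2-{[(tert-butyldimethylsilyl)oxy]methyl}-1-[(3E)-pent-3-en-1-yn-1-yl]cyclohex-2-en-1-ol, C1 epimers | C/C=C/C#CC1(O)C[C@H](O[Si](C)(C)C(C)(C)C)CC=C1CO[Si](C)(C)C(C)(C)C | intermediate
13 | (5S)-5-[(tert-butyldimethylsilyl)oxy]-2-{[(tert-butyldimethylsilyl)oxy]methyl}-3-[(3E)-pent-3-en-1-yn-1-yl]cyclohex-2-en-1-one | C/C=C/C#CC1=C(CO[Si](C)(C)C(C)(C)C)C(=O)C[C@@H](O[Si](C)(C)C(C)(C)C)C1 | intermediate
14 | (5S)-5-[(tert-butyldimethylsilyl)oxy]-2-(hydroxymethyl)-3-[(3E)-pent-3-en-1-yn-1-yl]cyclohex-2-en-1-one | C/C=C/C#CC1=C(CO)C(=O)C[C@@H](O[Si](C)(C)C(C)(C)C)C1 | intermediate (not isolated)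
15 | (6S)-6-[(tert-butyldimethylsilyl)oxy]-3-[(1E)-prop-1-en-1-yl]-6,7-dihydro-1H-isochromen-8(5H)-one | C/C=C/C1=CC2=C(CO1)C(=O)C[C@@H](O[Si](C)(C)C(C)(C)C)C2 | intermediate
16 | (6S,7R)-6-[(tert-butyldimethylsilyl)oxy]-7-methyl-3-[(1E)-prop-1-en-1-yl]-6,7-dihydro-1H-isochromen-8(5H)-one (major epimer shown; 7S epimer carried along) | C/C=C/C1=CC2=C(CO1)C(=O)[C@H](C)[C@@H](O[Si](C)(C)C(C)(C)C)C2 | intermediate
17 | methyl 3-oxobutanoate | COC(=O)CC(C)=O | starting material
18 | methyl 2,4-dihydroxy-6-methylbenzoate | COC(=O)c1c(C)cc(O)cc1O | intermediate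
19 | methyl 2-hydroxy-6-methyl-4-(tosyloxy)benzoate | COC(=O)c1c(C)cc(OS(=O)(=O)c2ccc(C)cc2)cc1O | intermediate (not isolated)
20 | methyl 2-methoxy-6-methyl-4-(tosyloxy)benzoate | COC(=O)c1c(C)cc(OS(=O)(=O)c2ccc(C)cc2)cc1OC | intermediate
21 | 4-hydroxy-2-methoxy-6-methylbenzoic acid | COc1cc(O)cc(C)c1C(=O)O | intermediate
22 | triisopropylsilyl 2-methoxy-6-methyl-4-[(triisopropylsilyl)oxy]benzoate | COc1cc(O[Si](C(C)C)(C(C)C)C(C)C)cc(C)c1C(=O)O[Si](C(C)C)(C(C)C)C(C)C | intermediate (not isolated)
23 | 2-methoxy-6-methyl-4-[(triisopropylsilyl)oxy]benzoic acid | COc1cc(O[Si](C(C)C)(C(C)C)C(C)C)cc(C)c1C(=O)O | intermediate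
24 | manganese tris{2-methoxy-6-methyl-4-[(triisopropylsilyl)oxy]benzoate} | [Mn+3].[O-]C(=O)c1c(C)cc(O[Si](C(C)C)(C(C)C)C(C)C)cc1OC.[O-]C(=O)c1c(C)cc(O[Si](C(C)C)(C(C)C)C(C)C)cc1OC.[O-]C(=O)c1c(C)cc(O[Si](C(C)C)(C(C)C)C(C)C)cc1OC | intermediate (not isolated)
25 | (6S,7R)-6-[(tert-butyldimethylsilyl)oxy]-7-methyl-8-oxo-3-[(1E)-prop-1-en-1-yl]-5,6,7,8-tetrahydro-1H-isochromen-7-yl 2-methoxy-6-methyl-4-[(triisopropylsilyl)oxy]benzoate | C/C=C/C1=CC2=C(CO1)C(=O)[C@](C)(OC(=O)c1c(C)cc(O[Si](C(C)C)(C(C)C)C(C)C)cc1OC)[C@@H](O[Si](C)(C)C(C)(C)C)C2 | intermediate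
26 | (6S,7R)-6-hydroxy-7-methyl-8-oxo-3-[(1E)-prop-1-en-1-yl]-5,6,7,8-tetrahydro-1H-isochromen-7-yl 4-hydroxy-2-methoxy-6-methylbenzoate | C/C=C/C1=CC2=C(CO1)C(=O)[C@](C)(OC(=O)c1c(C)cc(O)cc1OC)[C@@H](O)C2 | target

**Step count and risks**
Total: 16 steps. Longest linear sequence: 11 steps (1, 2, 3, 4, 5, 7, 8, 9, 10, 15, 16). The acid branch is steps 11–14 and the enyne branch is step 6.

The three steps most likely to fail:

Step 15. The trivalent manganese enolate may lose the β-silyloxy group (leading to the aromatic 8-hydroxyisochromene), and transfer of a hindered aroate to a tertiary radical may be slow. Fallback, from 16 back to 25 by a polar route: form the potassium enolate of 16 with KN(SiMe3)2 in THF at −78 °C and hydroxylate it with 2-(phenylsulfonyl)-3-phenyloxaziridine, again anti to OTBS, to give (6S,7R)-6-[(tert-butyldimethylsilyl)oxy]-7-hydroxy-7-methyl-3-[(1E)-prop-1-en-1-yl]-6,7-dihydro-1H-isochromen-8(5H)-one F1. Convert acid 23 with 1-chloro-N,N,2-trimethylprop-1-en-1-amine in CH2Cl2 into 2-methoxy-6-methyl-4-[(triisopropylsilyl)oxy]benzoyl chloride F2. Then acylate the lithium alkoxide of F1 (LiN(SiMe3)2, THF, −78 to 0 °C) with F2, which gives 25.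

Step 9. The gold salt may also cleave the secondary silyl ether, add methanol to the ynenone, or give 5-exo closure. Fallback, from 13 back to 15 by electrophile-driven ring closure: cleave only the primary silyl ether with HF·pyridine in THF/pyridine at 0 °C and isolate 14. Treat 14 with I2 and NaHCO3 in MeCN to effect 6-endo iodocyclisation to (6S)-6-[(tert-butyldimethylsilyl)oxy]-4-iodo-3-[(1E)-prop-1-en-1-yl]-6,7-dihydro-1H-isochromen-8(5H)-one F3. Remove the iodine with Bu3SnH and catalytic Pd(PPh3)4 in THF, which gives 15.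

Step 8. The chromate ester of a carbinol that is both allylic and propargylic may rearrange through the alkyne, or the acidic oxidant may strip the primary silyl ether. Fallback, from 12 back to 13 with transposition and oxidation separated: isomerise 12 with catalytic Re2O7 in Et2O at −20 °C (perrhenate-ester 1,3-shift, driven by enyne conjugation) to (5S)-5-[(tert-butyldimethylsilyl)oxy]-2-{[(tert-butyldimethylsilyl)oxy]methyl}-3-[(3E)-pent-3-en-1-yn-1-yl]cyclohex-2-en-1-ol F4 (C1 epimers). Oxidise F4 with MnO2 in CH2Cl2, which gives 13.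

**Further compounds**
F1 | step 15 | (6S,7R)-6-[(tert-butyldimethylsilyl)oxy]-7-hydroxy-7-methyl-3-[(1E)-prop-1-en-1-yl]-6,7-dihydro-1H-isochromen-8(5H)-one | C/C=C/C1=CC2=C(CO1)C(=O)[C@](C)(O)[C@@H](O[Si](C)(C)C(C)(C)C)C2
F2 | step 15 | 2-methoxy-6-methyl-4-[(triisopropylsilyl)oxy]benzoyl chloride | COc1cc(O[Si](C(C)C)(C(C)C)C(C)C)cc(C)c1C(Cl)=O
F3 | step 9 | (6S)-6-[(tert-butyldimethylsilyl)oxy]-4-iodo-3-[(1E)-prop-1-en-1-yl]-6,7-dihydro-1H-isochromen-8(5H)-one | C/C=C/C1=C(I)C2=C(CO1)C(=O)C[C@@H](O[Si](C)(C)C(C)(C)C)C2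
F4 | step 8 | (5S)-5-[(tert-butyldimethylsilyl)oxy]-2-{[(tert-butyldimethylsilyl)oxy]methyl}-3-[(3E)-pent-3-en-1-yn-1-yl]cyclohex-2-en-1-ol (C1 epimers) | C/C=C/C#CC1=C(CO[Si](C)(C)C(C)(C)C)C(O)C[C@@H](O[Si](C)(C)C(C)(C)C)C1
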